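**Retrosynthetic overview**

1. The labile (Z)-enal is made last, by MnO2 oxidation of a (Z)-allylic alcohol that comes from Stille coupling at C5–Br of ring A with (Z)-Bu3SnCH=CHCH2OH; nothing is deprotected after the enal exists.
2. Ring B (bond O1–C2, stereocentres C2 and C3) comes from a chiral phosphoric acid cyclization of a flat, achiral stilbene that already carries the 4-hydroxybenzoate ester.
3. Feature used: the free 4'-OH of the guaiacyl ring C is para to C2, so a C2=C3 stilbene is a latent para-quinone methide, and the phenol oxygen O1 on C7a of ring A ends the five-atom chain O1–C7a–C3a–C3–C2. Protonation of C3 followed by O1→C2 addition therefore closes ring B.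
4. The stilbene comes from fluoride desilylation, after selective acylation of an allylic alcohol, after iBu2AlH opening of a 3-arylidenebenzofuran-2(3H)-one, after Knoevenagel condensation of 5-bromo-7-methoxybenzofuran-2(3H)-one with O-silyl vanillin; the lactone comes from 4-bromoguaiacol and glyoxylic acid.
5. Ring order: rings A, C and D (the benzoate ring) are bought; the lactone ring made in step 2 is opened again in step 5; ring B is the only ring of the target that is formed, in step 9.

Key step: step 9

**Remarks on the chemistry**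

- Benzofuran numbering of the target is used for the stilbene carbons throughout: C2 bears ring C, C3 bears ring A and the CH2O arm.
- TRIP is 3,3'-bis(2,4,6-triisopropylphenyl)-1,1'-binaphthyl-2,2'-diyl hydrogen phosphate. Which enantiomer of the acid leads to the (2S,3R) series has to be settled in the first run.
- Compounds 8, 9, 14 and 15 are drawn as the E isomers expected from the condensation. The C2=C3 geometry is erased in step 9, so a mixture of isomers can be carried.
- The ring D phenol is left free from step 8 on, so that no deprotection has to follow formation of the (Z)-enal.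
- Glyoxylic acid is used as its commercial 50% aqueous solution.

**Route**

Step 1
Reactants: 1 4-bromo-2-methoxyphenol; 2 glyoxylic acid
Product: 3 2-(5-bromo-2-hydroxy-3-methoxyphenyl)-2-hydroxyacetic acid (racemic)
Conditions: NaOH, H2O, rt to 40 °C; then HCl (aq.)
Reagents that add atoms: none
Why: Base-mediated ortho-hydroxyalkylation of a phenoxide by glyoxylate (electrophilic aromatic substitution of the Lederer–Manasse type): the para position carries bromine and one ortho position the methoxy group, so C6 is the only activated free carbon; the new carbinol centre is racemic and is removed in step 2.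

Step 2
Reactants: 3 2-(5-bromo-2-hydroxy-3-methoxyphenyl)-2-hydroxyacetic acid
Product: 5 5-bromo-7-methoxy-1-benzofuran-2(3H)-one, via hydroxyarylacetic acid 4 (not isolated)
Conditions: SnCl2·2H2O, conc. HCl, AcOH, 80 °C; then TsOH·H2O (cat.), PhMe, reflux, Dean–Stark
Reagents that add atoms: none
Why: Reductive deoxygenation of the benzylic hydroxyl of a hydroxymandelic acid (ionization to the phenol-stabilized benzylic cation and two-electron reduction by divalent tin, which leaves the aryl bromide alone), followed by acid-catalysed lactonization of the 2-hydroxyarylacetic acid (intramolecular Fischer esterification to a five-membered ring).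

Step 3
Reactants: 6 vanillin
Product: 7 3-methoxy-4-(triisopropylsilyloxy)benzaldehyde
Conditions: iPr3SiCl, imidazole, DMF, rt
Reagents that add atoms: triisopropylsilyl chloride, CC(C)[Si](Cl)(C(C)C)C(C)C
Why: Imidazole-promoted silylation of the phenol (silyl ether protection); the bulky triisopropylsilyl ether is chosen to withstand the amine catalyst of step 4 and the hydride of step 5.

Step 4
Reactants: 5 5-bromo-7-methoxy-1-benzofuran-2(3H)-one; 7 3-methoxy-4-(triisopropylsilyloxy)benzaldehyde
Product: 8 (E)-5-bromo-7-methoxy-3-[3-methoxy-4-(triisopropylsilyloxy)benzylidene]-1-benzofuran-2(3H)-one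
Conditions: piperidine (cat.), AcOH (cat.), PhMe, reflux, Dean–Stark
Reagents that add atoms: none
Why: Knoevenagel condensation: the lactone CH2 is acidic because its enolate is an aromatic benzofuran-2-olate, and dehydration of the aldol adduct should favour the E isomer with the aryl group away from the lactone carbonyl.

Step 5
Reactants: 8 (E)-5-bromo-7-methoxy-3-[3-methoxy-4-(triisopropylsilyloxy)benzylidene]-1-benzofuran-2(3H)-one
Product: 9 (E)-2-(5-bromo-2-hydroxy-3-methoxyphenyl)-3-[3-methoxy-4-(triisopropylsilyloxy)phenyl]prop-2-en-1-ol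
Conditions: iBu2AlH (3.5 equiv), CH2Cl2, −78 to 0 °C; aq. KNaC4H4O6 (potassium sodium tartrate) work-up
Reagents that add atoms: none
Why: 1,2-Reduction of the unsaturated aryl lactone by iBu2AlH: the lactol aluminate opens to the aryloxide and the enal, which is reduced again, so the lactone carbonyl becomes the allylic CH2OH and the ring A phenol is set free without touching the C=C bond, the aryl bromide or the silyl ether.

Step 6
Reactants: 10 4-hydroxybenzoic acid
Product: 12 4-(tert-butyldimethylsilyloxy)benzoic acid, via bis-silylated ester 11 (not isolated)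
Conditions: tBuMe2SiCl (2.2 equiv), imidazole, DMF, rt; then AcOH/THF/H2O, rt
Reagents that add atoms: tert-butyldimethylsilyl chloride, CC(C)(C)[Si](C)(C)Cl
Why: Silylation of both the phenol and the acid, then selective hydrolysis of the labile silyl ester in aqueous acetic acid, which leaves the aryl silyl ether in place (silyl ether protection with silyl ester cleavage).

Step 7
Reactants: 9 (E)-2-(5-bromo-2-hydroxy-3-methoxyphenyl)-3-[3-methoxy-4-(triisopropylsilyloxy)phenyl]prop-2-en-1-ol; 12 4-(tert-butyldimethylsilyloxy)benzoic acid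
Product: 14 (E)-2-(5-bromo-2-hydroxy-3-methoxyphenyl)-3-[3-methoxy-4-(triisopropylsilyloxy)phenyl]prop-2-en-1-yl 4-(tert-butyldimethylsilyloxy)benzoate, via acid chloride 13 (not isolated)
Conditions: 12, (COCl)2, DMF (cat.), CH2Cl2, 0 °C to rt, evaporate; then 9, pyridine, CH2Cl2, −40 to 0 °C
Reagents that add atoms: none
Why: Acid chloride formation by the oxalyl chloride/DMF (Vilsmeier-type) method and nucleophilic acyl substitution on the primary allylic alcohol; with pyridine and no acyl-transfer catalyst the neutral ring A phenol, flanked by two ortho substituents and hydrogen-bonded to its methoxy group, should not compete, and acylation is preferred to activation of the alcohol (Mitsunobu) because an activated allylic carbon would be attacked by that phenol.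

Step 8
Reactants: 14 (E)-2-(5-bromo-2-hydroxy-3-methoxyphenyl)-3-[3-methoxy-4-(triisopropylsilyloxy)phenyl]prop-2-en-1-yl 4-(tert-butyldimethylsilyloxy)benzoate
Product: 15 (E)-2-(5-bromo-2-hydroxy-3-methoxyphenyl)-3-(4-hydroxy-3-methoxyphenyl)prop-2-en-1-yl 4-hydroxybenzoate
Conditions: Bu4NF, AcOH, THF, 0 °C to rt
Reagents that add atoms: none
Why: Fluoride-mediated cleavage of both aryl silyl ethers (Si–F bond formation); acetic acid buffering keeps the liberated phenols protonated, so that the 4-hydroxycinnamyl ester does not eliminate benzoate through its phenoxide.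

Step 9
Reactants: 15 (E)-2-(5-bromo-2-hydroxy-3-methoxyphenyl)-3-(4-hydroxy-3-methoxyphenyl)prop-2-en-1-yl 4-hydroxybenzoate
Product: 17 [(2S,3R)-5-bromo-2-(4-hydroxy-3-methoxyphenyl)-7-methoxy-2,3-dihydro-1-benzofuran-3-yl]methyl 4-hydroxybenzoate, via para-quinone methide 16 (not isolated)
Conditions: TRIP (10 mol%; the enantiomer that leads to the (2S,3R) product), PhMe/CH2Cl2 (4:1, 0.02 M), 0 °C to rt
Reagents that add atoms: none
Why: Proposed new method: the acid is anchored by a hydrogen bond from the ring A phenol to its P=O oxygen and hands its proton to C3, the nucleophilic β-carbon of the 4-hydroxystyrene unit of ring C, which gives para-quinone methide 16 (at first as its O-protonated form paired with the chiral phosphate); the phosphate then takes the proton of the ring A phenol as O1 adds to the methide carbon C2, and ring C becomes aromatic again. The closest known reactions are chiral phosphoric acid-catalysed additions to para-quinone methides and to quinone methides generated in situ from hydroxystyrenes; an enantioselective protonation of a stilbene carbon followed by intramolecular oxa-1,6-addition has not been shown. Ring B closes by 5-exo-trig attack of O1 on the exocyclic C2=C1' bond of 16, which is formally a 5-endo hydroalkoxylation of the stilbene. C3 (R) is set by the face on which the chiral ion pair delivers the proton, and C2 (S) follows from C3, because A(1,3) strain keeps the C3–H bond in the plane of the methide so that O1 adds with ring C ending trans to the CH2O arm, and reversible opening of the benzylic C2–O1 bond under the acid would take any cis isomer to trans. The step needs protonation at C3 and not at C2 (which would give an ortho-quinone methide of ring A that cannot cyclize) and no ionization of the allylic ester; ring A is twisted out of conjugation by its two ortho substituents, the CH2O ester arm destabilizes a cation at C3, wrong protonation is reversible, and the benzoate is a poor leaving group toward a weak acid in a non-polar solvent.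

Step 10
Reactants: 18 prop-2-yn-1-ol
Product: 19 (Z)-3-(tributylstannyl)prop-2-en-1-ol
Conditions: LiAlH4, THF, 0 °C to rt; then Bu3SnOTf, −78 °C to rt; H2O
Reagents that add atoms: tributyltin trifluoromethanesulfonate, CCCC[Sn](CCCC)(CCCC)OS(=O)(=O)C(F)(F)F
Why: Hydroxyl-directed trans-hydroalumination of the propargylic alcohol places aluminium on C3 cis to the CH2O group in a five-membered alanate, and tin-for-aluminium exchange with retention gives the (Z)-vinylstannane.

Step 11
Reactants: 17 [(2S,3R)-5-bromo-2-(4-hydroxy-3-methoxyphenyl)-7-methoxy-2,3-dihydro-1-benzofuran-3-yl]methyl 4-hydroxybenzoate; 19 (Z)-3-(tributylstannyl)prop-2-en-1-ol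
Product: 20 [(2S,3R)-2-(4-hydroxy-3-methoxyphenyl)-5-[(Z)-3-hydroxyprop-1-en-1-yl]-7-methoxy-2,3-dihydro-1-benzofuran-3-yl]methyl 4-hydroxybenzoate
Conditions: Pd(PtBu3)2 (5 mol%), CsF, 1,4-dioxane, 50 °C
Reagents that add atoms: none
Why: Stille cross-coupling (oxidative addition of the electron-rich aryl bromide to zerovalent palladium bearing the bulky electron-rich phosphine, fluoride-assisted transmetalation, reductive elimination), which proceeds with retention of the alkene geometry and tolerates the free phenols, the ester and the primary alcohol.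

Step 12
Reactants: 20 [(2S,3R)-2-(4-hydroxy-3-methoxyphenyl)-5-[(Z)-3-hydroxyprop-1-en-1-yl]-7-methoxy-2,3-dihydro-1-benzofuran-3-yl]methyl 4-hydroxybenzoate
Product: 21 [(2S,3R)-2-(4-hydroxy-3-methoxyphenyl)-7-methoxy-5-[(Z)-3-oxoprop-1-en-1-yl]-2,3-dihydro-1-benzofuran-3-yl]methyl 4-hydroxybenzoate (CNP0400980.1)
Conditions: MnO2 (activated, excess), CH2Cl2, rt, dark
Reagents that add atoms: none
Why: Chemoselective heterogeneous oxidation of an allylic (cinnamyl-type) alcohol to the enal by MnO2 under neutral conditions, which leaves the benzoate and both stereocentres alone and, at room temperature in the dark, should keep the Z geometry.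

**Compound list**

1 | 4-bromo-2-methoxyphenol | COc1cc(Br)ccc1O | starting material
2 | glyoxylic acid | OC(=O)C=O | starting material
3 | 2-(5-bromo-2-hydroxy-3-methoxyphenyl)-2-hydroxyacetic acid (racemic) | COc1cc(Br)cc(C(O)C(=O)O)c1O | intermediate
4 | 2-(5-bromo-2-hydroxy-3-methoxyphenyl)acetic acid | COc1cc(Br)cc(CC(=O)O)c1O | intermediate
5 | 5-bromo-7-methoxy-1-benzofuran-2(3H)-one | COc1cc(Br)cc2CC(=O)Oc12 | intermediate
6 | vanillin | COc1cc(C=O)ccc1O | starting material
7 | 3-methoxy-4-(triisopropylsilyloxy)benzaldehyde | COc1cc(C=O)ccc1O[Si](C(C)C)(C(C)C)C(C)C | intermediate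
8 | (E)-5-bromo-7-methoxy-3-[3-methoxy-4-(triisopropylsilyloxy)benzylidene]-1-benzofuran-2(3H)-one | COc1cc(Br)cc2/C(=C\c3ccc(O[Si](C(C)C)(C(C)C)C(C)C)c(OC)c3)C(=O)Oc12 | intermediate
9 | (E)-2-(5-bromo-2-hydroxy-3-methoxyphenyl)-3-[3-methoxy-4-(triisopropylsilyloxy)phenyl]prop-2-en-1-ol | COc1cc(Br)cc(/C(CO)=C\c2ccc(O[Si](C(C)C)(C(C)C)C(C)C)c(OC)c2)c1O | intermediate
10 | 4-hydroxybenzoic acid | OC(=O)c1ccc(O)cc1 | starting material
11 | tert-butyldimethylsilyl 4-(tert-butyldimethylsilyloxy)benzoate | CC(C)(C)[Si](C)(C)OC(=O)c1ccc(O[Si](C)(C)C(C)(C)C)cc1 | intermediate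
12 | 4-(tert-butyldimethylsilyloxy)benzoic acid | CC(C)(C)[Si](C)(C)Oc1ccc(C(=O)O)cc1 | intermediate
13 | 4-(tert-butyldimethylsilyloxy)benzoyl chloride | CC(C)(C)[Si](C)(C)Oc1ccc(C(=O)Cl)cc1 | intermediate
14 | (E)-2-(5-bromo-2-hydroxy-3-methoxyphenyl)-3-[3-methoxy-4-(triisopropylsilyloxy)phenyl]prop-2-en-1-yl 4-(tert-butyldimethylsilyloxy)benzoate | COc1cc(Br)cc(/C(COC(=O)c2ccc(O[Si](C)(C)C(C)(C)C)cc2)=C\c2ccc(O[Si](C(C)C)(C(C)C)C(C)C)c(OC)c2)c1O | intermediate
15 | (E)-2-(5-bromo-2-hydroxy-3-methoxyphenyl)-3-(4-hydroxy-3-methoxyphenyl)prop-2-en-1-yl 4-hydroxybenzoate | COc1cc(Br)cc(/C(COC(=O)c2ccc(O)cc2)=C\c2ccc(O)c(OC)c2)c1O | intermediate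
16 | (2R)-2-(5-bromo-2-hydroxy-3-methoxyphenyl)-3-(3-methoxy-4-oxocyclohexa-2,5-dien-1-ylidene)propyl 4-hydroxybenzoate | COC1=CC(=C[C@@H](COC(=O)c2ccc(O)cc2)c2cc(Br)cc(OC)c2O)C=CC1=O | intermediate
17 | [(2S,3R)-5-bromo-2-(4-hydroxy-3-methoxyphenyl)-7-methoxy-2,3-dihydro-1-benzofuran-3-yl]methyl 4-hydroxybenzoate | COc1cc([C@H]2Oc3c(OC)cc(Br)cc3[C@@H]2COC(=O)c2ccc(O)cc2)ccc1O | intermediate
18 | prop-2-yn-1-ol | C#CCO | starting material
19 | (Z)-3-(tributylstannyl)prop-2-en-1-ol | CCCC[Sn](CCCC)(CCCC)/C=C\CO | intermediate
20 | [(2S,3R)-2-(4-hydroxy-3-methoxyphenyl)-5-[(Z)-3-hydroxyprop-1-en-1-yl]-7-methoxy-2,3-dihydro-1-benzofuran-3-yl]methyl 4-hydroxybenzoate | COc1cc([C@H]2Oc3c(OC)cc(/C=C\CO)cc3[C@@H]2COC(=O)c2ccc(O)cc2)ccc1O | intermediate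
21 | [(2S,3R)-2-(4-hydroxy-3-methoxyphenyl)-7-methoxy-5-[(Z)-3-oxoprop-1-en-1-yl]-2,3-dihydro-1-benzofuran-3-yl]methyl 4-hydroxybenzoate (CNP0400980.1) | COc1cc([C@H]2Oc3c(OC)cc(/C=C\C=O)cc3[C@@H]2COC(=O)c2ccc(O)cc2)ccc1O | target

**Step count and risks**

Total step count: 12. Longest linear sequence: 9 steps (steps 1, 2, 4, 5, 7, 8, 9, 11, 12); steps 3, 6 and 10 are side branches.

Steps most likely to fail:

1. Step 9 (Proposed new method). The acid may be too weak to protonate C3. The allylic ester may ionize instead, with loss of 4-hydroxybenzoic acid and aromatization to a benzofuran. Proton delivery may show poor facial selectivity, or the enantiomeric purity may erode through reversible ring opening. The first variation inside the step is the more acidic N-triflylphosphoramide on the same binaphthyl backbone, used as whichever enantiomer delivers 17. The fallback uses known chemistry, sets out from 15 and comes back at 17. Catalyst control is given up and 15 is cyclized with an achiral Brønsted acid (TsOH·H2O cat., CH2Cl2, rt), the known acid-catalysed cycloisomerization of 2-hydroxystilbenes to trans-2-aryl-2,3-dihydrobenzofurans. Under thermodynamic control this should give racemic trans material, that is 17 together with its enantiomer [(2R,3S)-5-bromo-2-(4-hydroxy-3-methoxyphenyl)-7-methoxy-2,3-dihydro-1-benzofuran-3-yl]methyl 4-hydroxybenzoate F1. The two are separated by preparative chromatography on a chiral stationary phase, and 17 goes on to step 11.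

2. Step 12. The push–pull (Z)-enal may isomerize to the E isomer on the oxidant surface or during purification, and the free guaiacyl phenol may be oxidized by MnO2; the preceding Stille step carries a smaller risk of geometry loss. The fallback sets out from 17, so it replaces steps 11 and 12, and comes back at 21. Sonogashira coupling of 17 with 3,3-diethoxyprop-1-yne (PdCl2(PPh3)2, CuI, Et3N, DMF, 70 °C) should give the alkynyl acetal [(2S,3R)-5-(3,3-diethoxyprop-1-yn-1-yl)-2-(4-hydroxy-3-methoxyphenyl)-7-methoxy-2,3-dihydro-1-benzofuran-3-yl]methyl 4-hydroxybenzoate F3. Semi-hydrogenation over Pd/CaCO3 poisoned with Pb(OAc)2 and quinoline (H2, 1 atm, EtOAc) should give the (Z)-alkenyl acetal [(2S,3R)-5-[(Z)-3,3-diethoxyprop-1-en-1-yl]-2-(4-hydroxy-3-methoxyphenyl)-7-methoxy-2,3-dihydro-1-benzofuran-3-yl]methyl 4-hydroxybenzoate F4. Hydrolysis of the acetal with oxalic acid on wet silica gel (CH2Cl2, 0 °C) then leads to 21, and no oxidant meets the free phenols.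

3. Step 7. The ring A phenol may be acylated in competition with the allylic alcohol, or the reaction may stall before full conversion. The fallback sets out from 9 and comes back at 14. Both oxygens of 9 are acylated with an excess of acid chloride 13 (Et3N, DMAP cat., CH2Cl2, rt) to the bis-ester (E)-2-{5-bromo-2-[4-(tert-butyldimethylsilyloxy)benzoyloxy]-3-methoxyphenyl}-3-[3-methoxy-4-(triisopropylsilyloxy)phenyl]prop-2-en-1-yl 4-(tert-butyldimethylsilyloxy)benzoate F2. The phenolic ester is then removed selectively by aminolysis with pyrrolidine (THF, 0 °C), since aryl esters are cleaved by amines far faster than alkyl esters, which returns 14. Partial loss of the benzoate silyl group at this point would do no harm, because step 8 removes it anyway.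

**Further compounds**

F1 | step 9 | [(2R,3S)-5-bromo-2-(4-hydroxy-3-methoxyphenyl)-7-methoxy-2,3-dihydro-1-benzofuran-3-yl]methyl 4-hydroxybenzoate | COc1cc([C@@H]2Oc3c(OC)cc(Br)cc3[C@H]2COC(=O)c2ccc(O)cc2)ccc1O
F2 | step 7 | (E)-2-{5-bromo-2-[4-(tert-butyldimethylsilyloxy)benzoyloxy]-3-methoxyphenyl}-3-[3-methoxy-4-(triisopropylsilyloxy)phenyl]prop-2-en-1-yl 4-(tert-butyldimethylsilyloxy)benzoate | COc1cc(Br)cc(/C(COC(=O)c2ccc(O[Si](C)(C)C(C)(C)C)cc2)=C\c2ccc(O[Si](C(C)C)(C(C)C)C(C)C)c(OC)c2)c1OC(=O)c1ccc(O[Si](C)(C)C(C)(C)C)cc1
F3 | step 12 | [(2S,3R)-5-(3,3-diethoxyprop-1-yn-1-yl)-2-(4-hydroxy-3-methoxyphenyl)-7-methoxy-2,3-dihydro-1-benzofuran-3-yl]methyl 4-hydroxybenzoate | COc1cc([C@H]2Oc3c(OC)cc(C#CC(OCC)OCC)cc3[C@@H]2COC(=O)c2ccc(O)cc2)ccc1O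
F4 | step 12 | [(2S,3R)-5-[(Z)-3,3-diethoxyprop-1-en-1-yl]-2-(4-hydroxy-3-methoxyphenyl)-7-methoxy-2,3-dihydro-1-benzofuran-3-yl]methyl 4-hydroxybenzoate | COc1cc([C@H]2Oc3c(OC)cc(/C=C\C(OCC)OCC)cc3[C@@H]2COC(=O)c2ccc(O)cc2)ccc1O
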